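Count the base.

    electrophile + nucleophile → acid set free + product (k1 = 670 M⁻¹ s⁻¹)
    free base + product ⇌ idle adduct, settled at all times (K2 = 4600 M⁻¹)
    nucleophile + acid set free ⇌ protonated nucleophile, settled at all times (K3 = 4.8 × 10⁵ M⁻¹)
    acid set free → by-product carried off (k4 = 0.042 s⁻¹)
    acid set free + free base ⇌ salt of the base, settled at all times (K5 = 2.1 × 10⁵ M⁻¹)

| flask | electrophile | free base | protonated nucleophile | time |
|---|---|---|---|---|
| Friday's | 0.50 mM | 2.70 equiv | 3.00 equiv | 12 s |
| Monday's | 0.50 mM | 1.20 equiv | 3.00 equiv | 12 s |
| Thursday's | 0.50 mM | 1.80 equiv | 3.00 equiv | 12 s |

1. part of the electrophile that has reacted at the end, Friday's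
2. part of the electrophile that has reacted at the end, Monday's
3. part of the electrophile that has reacted at the end, Thursday's
4. what raising the equivalents of free base from its lowest to its highest value here does to the part of the electrophile that has reacted (changes below 5 percentage points count as none) (it rises / it falls / no change)

- product is meant together with its idle adduct
- run time (Friday's): 12 s

Write x for the part of the electrophile that has reacted, and reckon every amount as a fraction of the electrophile charged. When the free base takes a proton from the protonated nucleophile, the sum of nucleophile and free base stays at the base charged. Each turnover, though, removes a nucleophile and sets free an acid that takes one more of the pair, so the sum falls by two for each turnover. On Monday's it reaches zero at 60.0%; call this L, the stall level, half the equivalents of free base charged.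

As a plain assumption of my own, used for each flask, give the nucleophile half of the sum, which is L − x. With s = 0.335 s⁻¹, the rate s(1 − x)(L − x) integrates to x = L(G − 1)/(G − L), where G = exp[s(1 − L)t].

Draw Monday's curve from this. It starts at a slope of 0.201 s⁻¹, crosses half the level at 2.51 s, and bends into L with a time constant of 7.46 s, reaching 54.5% at 12 s. The same formula gives 74.9% for Thursday's and 92.2% for Friday's, so the part reacted rises by 38 percentage points. This reckoning leaves out the idle adduct and the acid loss.

The forecast gave 80.5%, 53% and 67% for Friday's, Monday's and Thursday's, said that with more free base the part reacted it rises, and put the stall “at a point that scales with the base loading”.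

The flask gives 81.2%, 55.5% and 68.4%, and it rises by 26 points. My reckoning is 11 points high on Friday's, where idle adduct holds 42.4%, and 1 point low on Monday's, where it holds 8.65%. Monday's has not come to rest at 12 s, for at 120 s it stands at 93.5%, past L, with by-product grown from 0.0175 mM to 0.406 mM and free base moved from 6.68% to 6.07%. Over the 12 s itself, striking out the acid loss makes no difference to Monday's. Left as long, Thursday's reaches 97.9% and Friday's 99.9%.

On the neighbour of Monday's charged with 0.720 equiv of free base, L is 36.0%, and the formula gives 34.2%. That flask gives 42.3%, above its level, with 0.0941 mM of acid set free and 0.0279 mM of by-product standing at 12.0 s.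

The numbers are made up; the rest is arithmetic.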